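## Structural features

The target, 3,5-dibromo-2-(2,3,5-tribromo-4-hydroxyphenoxy)benzene-1,4-diol (15), is an achiral pentabrominated diphenyl ether. It has two benzene rings joined through one oxygen and no stereocentre, so no stereochemical relationships need to be set. Ring A is a differentiated bromohydroquinone (C1 ether oxygen, C2 OH, C3 H, C4 Br, C5 OH, C6 Br). Ring B is a tribromophenol (C1' ether oxygen, C2' H, C3' Br, C4' OH, C5' Br, C6' Br) with its hydroxyl para to the ether link. The ether oxygen is flanked by C2–O and C6–Br on ring A and by C6'–Br on ring B, so the diaryl ether is tri-ortho-substituted and a poor candidate for a late aryl–oxygen coupling. The fragile elements are the ring A hydroquinone, which electrophilic bromine oxidises to a quinone once both hydroxyls are free, the para-oxygenated phenols (ipso attack), and the aryl bromides (halogen–metal exchange, low-valent metals). The real difficulty is regiochemical: C3 must stay C–H although it is ortho to the C2 hydroxyl, and C6' must carry bromine although no phenol of the target directs there. The key step exploits the contiguous array C2(O)–C1(OAr)–C6(Br)–C5(O) of ring A. These four carbons have the substitution pattern of a 3-aryloxy-4-bromocyclobutenedione, so only C3 and C4 are added (as a vinyl group) and the C4–C5 bond is closed by ring expansion.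

## Logic of the disconnections

**15 ⇒ 14.** The two O–CH3 bonds at C2–O and C4'–O are the last to be broken in the forward sense. A free C2 hydroxyl would activate C3 and make ring A an oxidisable hydroquinone during halogenation, so both oxygens stay as methyl ethers until all bromines are in place. The demand is an ether cleavage that spares five C–Br bonds and the diaryl ether.

**14 ⇒ 13.** The C4–Br bond is cut. In 13 the only free phenol is at C5, its single open ortho position is C4, and C4 is also para to the aryloxy group. This leaves an arene with two adjacent ring hydrogens (C3, C4), the mark of a vinyl-derived two-carbon unit. The forward step must stop at monobromination and must not oxidise the para-methoxyphenol.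

**13 ⇒ 10.** The C4–C5 bond is cut and the C5–C2 σ bond of a four-membered ring is restored. C5, C6, C1 and C2 carry O, Br, OAr and O in exactly the order of a squarate, so ring A reduces to a cyclobutenone plus a vinyl group with the regiochemistry locked in the small ring. The forward step needs the vinyl group to rotate inward on ring opening and the ketene to close before it is intercepted.

**10 ⇒ 9.** The O–CH3 bond at the tertiary carbinol is cut. This methyl group is what later distinguishes the C2 oxygen from the C5 oxygen. The demand is etherification of a tertiary alcohol without base or nucleophile strong enough to displace the aryloxy group.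

**9 ⇒ 7 + 8.** The C2–C3 bond (carbinol carbon to vinyl carbon) is cut. This is a carbonyl addition to a cyclobutenedione, with C3 and C4 coming from a commercial two-carbon reagent. The forward step must attack the carbonyl next to the aryloxy-bearing carbon, must not displace the vinylic bromide or the aryloxide, and must not exchange ring B bromines.

**7 ⇒ 4 + 6.** The C1–O bond between the four-membered ring and the aryloxy oxygen is cut. The hindered diaryl ether oxygen is thus attached by addition–elimination at a vinylogous acyl bromide instead of by aryl–oxygen coupling, and ring B arrives complete with its three bromines. The demand is monosubstitution of a symmetrical dielectrophile.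

**6 ⇒ 5.** Both C–Br bonds are cut back to the vinylogous diacid. The demand is anhydrous handling of a moisture-sensitive dihalide.

**4 ⇒ 3.** The C6'–Br bond is cut. In the fragment the future ether oxygen is still a free phenol, so it directs bromine to its own ortho position and solves the C6' problem before the rings are joined. The demand is to stop at one of two equivalent ortho positions.

**3 ⇒ 1.** The C1'–O bond is cut back to C–H through a C–B bond. The only ring hydrogen of 1 without an ortho neighbour is para to the methoxy group, where sterically governed borylation places oxygen. The demand is C–H functionalisation that tolerates aryl bromides.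

## Other disconnections considered

**Alternative 1:** The cut runs through four C–Br bonds (C4, C6, C3', C5') of a halogen-free diaryl ether whose C2 oxygen is a mesylate, A2. Forward, four equivalents of elemental bromine in acetic acid would substitute every position ortho to the two free phenols and give A1.
- In favour: the carbon–oxygen skeleton comes first from cheap oxygenated benzenes, there is no cryogenic organometallic step and no strained ring, and the mesylate deactivates C3, which must remain C–H. In reagent simplicity and probably in scalability this plan is better than the chosen one.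
- Against: A1 holds only four of the five bromines. The fifth, at C6', is meta to the C4' hydroxyl on a ring already carrying two bromines, so it needs a separate undirected substitution that must stop at one of two equivalent positions and leave C3 alone.
- Against: ring B of A2 and A1 is a 4-aryloxyphenol, a type of arene that electrophilic bromine can attack ipso at C1' with oxidative loss of the ether. A2 itself still requires a diaryl ether coupling and differentiation of three oxygens.
- Comparison: in the chosen plan every bromine is either built into a fragment or placed by one phenol-directed substitution, whereas here regiocontrol rests on relative rates in one pot. Both rely on ortho direction by a free phenol, and on that point they are equal. The step counts are expected to be close, and the alternative could be shorter if A2 is quickly made.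

**Alternative 2:** The cut removes the C1'–O and C6'–Br bonds together across an aryne. Forward, a fluoride source would release the aryne from A4, the phenoxide of A5 would add at C1', and the C6' aryl anion would take bromine from an electrophilic bromine donor to give A3. One global demethylation would finish.
- In favour: two fully substituted rings are joined convergently under mild, transition-metal-free conditions, and the tri-ortho-substituted ether is formed without an Ullmann coupling. The C5' bromine should steer the nucleophile to the remote aryne carbon and place the negative charge beside the halogen. Only one step follows the key step, which is better than the two that follow the chosen one.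
- Against: the C6' anion sits next to the C5' bromine and can expel bromide to form a second aryne, or be protonated by the medium, before it is brominated. The electron-rich phenoxide of A5 competes with the aryl anion for the bromine donor, and a di-ortho-substituted phenoxide is a slow aryne trap. A4 and A5 are both multistep objects with their own regiochemical problems.
- Comparison: both plans avoid a classical diaryl ether coupling (equal). Convergence is better in the alternative, since both rings are complete before union. Mechanistically it is a three-component polar trapping with two selectivity demands, against a unimolecular pericyclic step with none. Overall step counts are expected to be similar, because the saving after the key step is spent on A4 and A5.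

**Alternative 3:** The cut dismantles ring B through C1'–C2', C3'–C4' and C4'–C5'. Forward, heating the zerovalent chromium carbene complex A7 (made from the phenol A5) with the alkyne A8 should give A6 by a Dötz benzannulation (alkyne insertion, CO insertion to a vinylketene complex, 6π closure). Ipso-bromodesilylation at C3' and C6', bromination at C5' and demethylation would follow.
- In favour: it is also a de novo arene synthesis through a ketene and a 6π closure, so mechanistically it stands on the same footing as the chosen step. The ether C–O bond is made at the carbene stage and not by aryl coupling (equal). The new hydroxyl emerges free while the other oxygens are ethers (equal), and the silyl groups mark two of the three bromine sites. The fully brominated ring A enters in one piece, which is a point in its favour over the chosen plan.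
- Against: aryloxycarbene complexes are far more labile than alkoxy ones, and A7 must come from a di-ortho-substituted phenol. The chromium is stoichiometric. Silyl-bearing partners tend to stop at stable silylvinylketenes.
- Against: after the key step three separate C–Br bonds must be formed on an oxidation-prone 4-aryloxyphenol. Two are ipso substitutions of unequal ease (C6' is meta to the phenol) and one is an ordinary bromination. With demethylation that makes about four steps after the key step against two.
- Comparison: the chosen route is expected to be shorter and is metal-free in the ring-forming step. The alternative is equal in oxygen differentiation and in avoiding an aryl ether coupling.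

Key step: step 7

Remark on the chemistry: 3,4-dibromocyclobut-3-ene-1,2-dione (6) is assumed to behave like the well-studied dichloride. The locants C1–C6 and C1'–C6' are those defined under "Structural features", not those of the systematic names. The carbonyl carbon, CBr, C(OAr), C(OMe), vinyl CH and vinyl CH2 of 10 map onto C5, C6, C1, C2, C3 and C4 of ring A.

## Route

Step 1
Reactants: 1 2,6-dibromoanisole
Product: 3 3,5-dibromo-4-methoxyphenol, via pinacol boronate 2 (not isolated)
Conditions: [Ir(OMe)(cod)]2 (1.5 mol %), 4,4'-di-tert-butyl-2,2'-bipyridine (3 mol %), B2pin2 (1.0 equiv), THF, 70 °C; evaporate; KHSO5 (as 2KHSO5·KHSO4·K2SO4), acetone/H2O, rt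
Reagents that add atoms: potassium peroxymonosulfate, [K+].[O-]S(=O)(=O)OO (the new oxygen); bis(pinacolato)diboron, CC1(C)OB(OC1(C)C)B1OC(C)(C)C(C)(C)O1 (its boryl group is carried only by 2)
Why: Iridium-catalysed C–H borylation is sterically governed and tolerates aryl bromides; the only C–H of 1 without an ortho substituent is para to the methoxy group. Oxidation of the C–B bond of 2 with peroxymonosulfate (boronate-to-phenol oxidation by 1,2-aryl shift) should then give 3 in the same flask.

Step 2
Reactants: 3 3,5-dibromo-4-methoxyphenol
Product: 4 2,3,5-tribromo-4-methoxyphenol
Conditions: NBS (1.0 equiv), anhydrous MeCN, 0 °C to rt, dark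
Reagents that add atoms: N-bromosuccinimide, O=C1CCC(=O)N1Br
Why: Phenol-directed electrophilic aromatic bromination; the two positions ortho to the hydroxyl are equivalent and the para position is blocked, so only mono- versus dibromination matters. That rests on the stoichiometry and on the deactivation by the first new bromine.

Step 3
Reactants: 5 squaric acid (3,4-dihydroxycyclobut-3-ene-1,2-dione)
Product: 6 3,4-dibromocyclobut-3-ene-1,2-dione
Conditions: (COBr)2 (2.5 equiv), DMF (cat.), CH2Cl2, reflux; evaporate, sublime, moisture excluded
Reagents that add atoms: oxalyl bromide, O=C(Br)C(=O)Br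
Why: Vilsmeier-type activation of the vinylogous carboxylic acid followed by bromide addition–elimination; this is the bromine counterpart of the standard preparation of squaric acid dichloride, and gas evolution drives it.

Step 4
Reactants: 4 2,3,5-tribromo-4-methoxyphenol; 6 3,4-dibromocyclobut-3-ene-1,2-dione
Product: 7 3-bromo-4-(2,3,5-tribromo-4-methoxyphenoxy)cyclobut-3-ene-1,2-dione
Conditions: 4 and iPr2NEt (1.0 equiv) added slowly to 6 (1.2 equiv), Et2O/toluene, −78 to 0 °C; filter, concentrate, crystallise (no aqueous work-up)
Reagents that add atoms: none
Why: Addition–elimination of a phenol at a vinylogous acyl bromide carbon (monosubstitution of a squaric dihalide). The first aryloxy group lowers the electrophilicity of the remaining C–Br through vinylogous ester resonance, and inverse addition to excess 6 holds back the second substitution.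

Step 5
Reactants: 7 3-bromo-4-(2,3,5-tribromo-4-methoxyphenoxy)cyclobut-3-ene-1,2-dione; 8 vinylmagnesium bromide
Product: 9 racemic 2-bromo-4-hydroxy-3-(2,3,5-tribromo-4-methoxyphenoxy)-4-vinylcyclobut-2-en-1-one
Conditions: 8 (1.05 equiv, slow addition), THF, −78 °C; sat. aq NH4Cl at −78 °C
Reagents that add atoms: none
Why: 1,2-Addition of a Grignard reagent to a cyclobutenedione; the carbonyl next to the aryloxy-bearing carbon is the one not deactivated as a vinylogous ester and should react first. Low temperature and a hard nucleophile disfavour displacement of the vinylic bromide and halogen–magnesium exchange. The new quaternary centre forms as a racemate and is destroyed in step 7.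

Step 6
Reactants: 9 racemic 2-bromo-4-hydroxy-3-(2,3,5-tribromo-4-methoxyphenoxy)-4-vinylcyclobut-2-en-1-one
Product: 10 racemic 2-bromo-4-methoxy-3-(2,3,5-tribromo-4-methoxyphenoxy)-4-vinylcyclobut-2-en-1-one
Conditions: MeI (10 equiv), Ag2O (2 equiv), CaSO4, MeCN, rt, dark
Reagents that add atoms: iodomethane, CI
Why: Purdie methylation, a neutral etherification commonly applied to squarate-derived tertiary 4-hydroxycyclobutenones. No strong base or free alkoxide is present to displace the aryloxy group, and the desiccant removes the water formed.

Step 7
Reactants: 10 racemic 2-bromo-4-methoxy-3-(2,3,5-tribromo-4-methoxyphenoxy)-4-vinylcyclobut-2-en-1-one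
Product: 13 2-bromo-4-methoxy-3-(2,3,5-tribromo-4-methoxyphenoxy)phenol, via dienylketene 11 (not isolated), via cyclohexadienone 12 (not isolated)
Conditions: degassed p-xylene (0.01 M), 135 °C, Ar
Reagents that add atoms: none
Why: Heat opens the C5–C2 σ bond of the cyclobutenone (carbonyl carbon to quaternary carbon) by a thermally allowed conrotatory 4π electrocyclic ring opening to the dienylketene 11. The methoxy group, the stronger π-donor on the quaternary carbon, rotates outward, so the vinyl group turns inward and ends cis to the ketene in (3Z)-11. A disrotatory 6π electrocyclisation then joins the ketene carbon (C5) to the vinyl terminus (C4) and closes ring A as the 2,4-dienone 12; this pericyclic 6π closure forms the only new ring. Enolisation of 12 to the phenol 13 is driven by aromatisation and makes the sequence irreversible. The closest known reaction type is the thermal ring expansion of squarate-derived 4-alkenyl-4-alkoxy- or 4-hydroxycyclobutenones to hydroquinone monoethers (Moore-type squarate benzannulation). No stereocentre is formed and the racemic quaternary centre of 10 is destroyed, so no stereocontrol is needed. The step needs the correct sense of rotation, which the 4-methoxy donor secures, and freedom from bimolecular capture of the ketene, which high dilution in an aprotic hydrocarbon secures; regiochemistry is not at issue because the order O–C(Br)–C(OAr)–C(OMe) is fixed in the four-membered ring.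

Step 8
Reactants: 13 2-bromo-4-methoxy-3-(2,3,5-tribromo-4-methoxyphenoxy)phenol
Product: 14 2,6-dibromo-4-methoxy-3-(2,3,5-tribromo-4-methoxyphenoxy)phenol
Conditions: NBS (1.0 equiv), anhydrous CH2Cl2, 0 °C, dark
Reagents that add atoms: N-bromosuccinimide, O=C1CCC(=O)N1Br
Why: Phenol-directed electrophilic aromatic bromination; C4 is the only open position ortho to the free C5 hydroxyl and is also para to the aryloxy group, whereas C3 is activated only by the methyl ether and ring B is deactivated by three bromines. Anhydrous conditions disfavour oxidative demethylation of the para-methoxyphenol to a quinone.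

Step 9
Reactants: 14 2,6-dibromo-4-methoxy-3-(2,3,5-tribromo-4-methoxyphenoxy)phenol
Product: 15 3,5-dibromo-2-(2,3,5-tribromo-4-hydroxyphenoxy)benzene-1,4-diol
Conditions: BBr3 (6 equiv), CH2Cl2, −78 °C to rt, Ar; ice/H2O; aq Na2S2O4 wash
Reagents that add atoms: none
Why: Boron tribromide cleavage of both aryl methyl ethers (Lewis acid complexation, then bromide attack at methyl). Aryl bromides and the diaryl ether are inert to it, and the reductive wash protects the freed hydroquinone from air oxidation.

## Compound list

1 | 2,6-dibromoanisole | COc1c(Br)cccc1Br | starting material
2 | 2-(3,5-dibromo-4-methoxyphenyl)-4,4,5,5-tetramethyl-1,3,2-dioxaborolane | COc1c(Br)cc(cc1Br)B1OC(C)(C)C(C)(C)O1 | intermediate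
3 | 3,5-dibromo-4-methoxyphenol | COc1c(Br)cc(O)cc1Br | intermediate
4 | 2,3,5-tribromo-4-methoxyphenol | COc1c(Br)cc(O)c(Br)c1Br | intermediate
5 | squaric acid (3,4-dihydroxycyclobut-3-ene-1,2-dione) | O=C1C(O)=C(O)C1=O | starting material
6 | 3,4-dibromocyclobut-3-ene-1,2-dione | O=C1C(Br)=C(Br)C1=O | intermediate
7 | 3-bromo-4-(2,3,5-tribromo-4-methoxyphenoxy)cyclobut-3-ene-1,2-dione | O=C1C(=O)C(Oc2cc(Br)c(OC)c(Br)c2Br)=C1Br | intermediate
8 | vinylmagnesium bromide | C=C[Mg]Br | starting material
9 | racemic 2-bromo-4-hydroxy-3-(2,3,5-tribromo-4-methoxyphenoxy)-4-vinylcyclobut-2-en-1-one | O=C1C(Br)=C(Oc2cc(Br)c(OC)c(Br)c2Br)C1(O)C=C | intermediate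
10 | racemic 2-bromo-4-methoxy-3-(2,3,5-tribromo-4-methoxyphenoxy)-4-vinylcyclobut-2-en-1-one | O=C1C(Br)=C(Oc2cc(Br)c(OC)c(Br)c2Br)C1(OC)C=C | intermediate
11 | (3Z)-2-bromo-4-methoxy-3-(2,3,5-tribromo-4-methoxyphenoxy)hexa-1,3,5-trien-1-one | O=C=C(Br)/C(Oc1cc(Br)c(OC)c(Br)c1Br)=C(\C=C)OC | intermediate
12 | 2-bromo-4-methoxy-3-(2,3,5-tribromo-4-methoxyphenoxy)cyclohexa-2,4-dien-1-one | O=C1CC=C(OC)C(Oc2cc(Br)c(OC)c(Br)c2Br)=C1Br | intermediate
13 | 2-bromo-4-methoxy-3-(2,3,5-tribromo-4-methoxyphenoxy)phenol | COc1ccc(O)c(Br)c1Oc1cc(Br)c(OC)c(Br)c1Br | intermediate
14 | 2,6-dibromo-4-methoxy-3-(2,3,5-tribromo-4-methoxyphenoxy)phenol | COc1cc(Br)c(O)c(Br)c1Oc1cc(Br)c(OC)c(Br)c1Br | intermediate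
15 | 3,5-dibromo-2-(2,3,5-tribromo-4-hydroxyphenoxy)benzene-1,4-diol | Oc1cc(Br)c(O)c(Br)c1Oc1cc(Br)c(O)c(Br)c1Br | target

## Step count and least certain steps

Total step count: 9. Longest linear sequence: 8 steps (steps 1, 2, 4, 5, 6, 7, 8, 9); step 3 is a one-step branch that joins at step 4.

**Step 7 (key step).** The most likely failure is bimolecular consumption of the electrophilic α-bromo dienylketene (acylation of the phenolic product, dimerisation), or thermal exchange of the labile aryloxy group, before the comparatively slow closure onto an unsubstituted vinyl group. The fallback changes the ring-closing manifold to the diradical cyclisation of an enynylketene, which for 4-alkynyl-4-hydroxycyclobutenones usually runs at lower temperature and ends in a stable quinone. It sets out from 7. Ethynylmagnesium bromide (THF, −78 °C) should give racemic 2-bromo-4-ethynyl-4-hydroxy-3-(2,3,5-tribromo-4-methoxyphenoxy)cyclobut-2-en-1-one F1. Heating in MeCN or toluene (80–110 °C) should give 2-bromo-3-(2,3,5-tribromo-4-methoxyphenoxy)cyclohexa-2,5-diene-1,4-dione F2 by ring opening, closure between the ketene carbon and the alkyne terminus, and hydrogen transfer from the hydroxyl. HBr in AcOH/CHCl3 at 0 °C should add in 1,4-fashion at the ring carbon para to the aryloxy group, because the carbonyl beside the aryloxy carbon is the one not deactivated as a vinylogous ester and that position is its β-carbon. This gives 3,5-dibromo-2-(2,3,5-tribromo-4-methoxyphenoxy)benzene-1,4-diol F3. BBr3 then cleaves the single methyl ether and the route is rejoined at 15.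

**Step 5.** The likely failures are addition–elimination at the bromine-bearing or aryloxy-bearing ring carbon instead of carbonyl addition, attack at the wrong carbonyl (aryloxy and bromine differentiate the two ketones less than alkoxy and alkyl do), and halogen–magnesium exchange on ring B. The fallback keeps bromine off the four-membered ring until the organometallic step is over. It sets out from 4. Purchased semisquaric acid with (COCl)2/DMF gives 3-chlorocyclobut-3-ene-1,2-dione F4, which with 4 and iPr2NEt should give 3-(2,3,5-tribromo-4-methoxyphenoxy)cyclobut-3-ene-1,2-dione F5. Vinylmagnesium bromide adds to the carbonyl next to the aryloxy carbon of this halogen-free dione, the usual regiochemistry of 3-alkoxycyclobutenediones, to give racemic 4-hydroxy-3-(2,3,5-tribromo-4-methoxyphenoxy)-4-vinylcyclobut-2-en-1-one F6. MeI/Ag2O gives racemic 4-methoxy-3-(2,3,5-tribromo-4-methoxyphenoxy)-4-vinylcyclobut-2-en-1-one F7. NBS in CH2Cl2 at 0 °C followed by 2,6-lutidine brominates the nucleophilic α-carbon of the β-aryloxy enone, and the route is rejoined at 10.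

**Step 4.** The likely failures are a second substitution leading to the bis-aryl ester and hydrolysis of the acyl-bromide-like C–Br during isolation. The fallback makes double substitution the intended reaction and desymmetrises by hydrolysis. It sets out from 6. Two equivalents of 4 with iPr2NEt should give 3,4-bis(2,3,5-tribromo-4-methoxyphenoxy)cyclobut-3-ene-1,2-dione F8. One equivalent of aqueous NaOH in THF at 0 °C should displace a single aryloxide, because the resulting squarate monoanion is no longer electrophilic, and acidification gives 3-hydroxy-4-(2,3,5-tribromo-4-methoxyphenoxy)cyclobut-3-ene-1,2-dione F9 with one equivalent of 4 recovered. (COBr)2/DMF, as in step 3, converts the vinylogous acid into the vinylogous acyl bromide and the route is rejoined at 7.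

**Step 3.** The likely failures are incomplete conversion of the insoluble diacid and hydrolysis of the dibromide on isolation. The fallback goes through the long-established dichloride and a halide exchange. It sets out from 5. (COCl)2 with catalytic DMF gives 3,4-dichlorocyclobut-3-ene-1,2-dione F10. Excess Me3SiBr with distillation of the volatile chlorosilane (acyl chloride to acyl bromide exchange) then rejoins the route at 6.

## Further compounds

F1 | step 7 | racemic 2-bromo-4-ethynyl-4-hydroxy-3-(2,3,5-tribromo-4-methoxyphenoxy)cyclobut-2-en-1-one | O=C1C(Br)=C(Oc2cc(Br)c(OC)c(Br)c2Br)C1(O)C#C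
F2 | step 7 | 2-bromo-3-(2,3,5-tribromo-4-methoxyphenoxy)cyclohexa-2,5-diene-1,4-dione | O=C1C=CC(=O)C(Oc2cc(Br)c(OC)c(Br)c2Br)=C1Br
F3 | step 7 | 3,5-dibromo-2-(2,3,5-tribromo-4-methoxyphenoxy)benzene-1,4-diol | Oc1cc(Br)c(O)c(Br)c1Oc1cc(Br)c(OC)c(Br)c1Br
F4 | step 5 | 3-chlorocyclobut-3-ene-1,2-dione | O=C1C=C(Cl)C1=O
F5 | step 5 | 3-(2,3,5-tribromo-4-methoxyphenoxy)cyclobut-3-ene-1,2-dione | O=C1C=C(Oc2cc(Br)c(OC)c(Br)c2Br)C1=O
F6 | step 5 | racemic 4-hydroxy-3-(2,3,5-tribromo-4-methoxyphenoxy)-4-vinylcyclobut-2-en-1-one | O=C1C=C(Oc2cc(Br)c(OC)c(Br)c2Br)C1(O)C=C
F7 | step 5 | racemic 4-methoxy-3-(2,3,5-tribromo-4-methoxyphenoxy)-4-vinylcyclobut-2-en-1-one | O=C1C=C(Oc2cc(Br)c(OC)c(Br)c2Br)C1(OC)C=C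
F8 | step 4 | 3,4-bis(2,3,5-tribromo-4-methoxyphenoxy)cyclobut-3-ene-1,2-dione | O=C1C(=O)C(Oc2cc(Br)c(OC)c(Br)c2Br)=C1Oc1cc(Br)c(OC)c(Br)c1Br
F9 | step 4 | 3-hydroxy-4-(2,3,5-tribromo-4-methoxyphenoxy)cyclobut-3-ene-1,2-dione | O=C1C(=O)C(O)=C1Oc1cc(Br)c(OC)c(Br)c1Br
F10 | step 3 | 3,4-dichlorocyclobut-3-ene-1,2-dione | O=C1C(Cl)=C(Cl)C1=O
A1 | alternative 1 | 3,5-dibromo-2-(3,5-dibromo-4-hydroxyphenoxy)-4-hydroxyphenyl methanesulfonate | CS(=O)(=O)Oc1cc(Br)c(O)c(Br)c1Oc1cc(Br)c(O)c(Br)c1
A2 | alternative 1 | 4-hydroxy-2-(4-hydroxyphenoxy)phenyl methanesulfonate | CS(=O)(=O)Oc1ccc(O)cc1Oc1ccc(O)cc1
A3 | alternative 2 | 1,3-dibromo-2,5-dimethoxy-4-(2,3,5-tribromo-4-methoxyphenoxy)benzene | COc1c(Br)cc(Oc2c(OC)cc(Br)c(OC)c2Br)c(Br)c1Br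
A4 | alternative 2 | 2,4-dibromo-3-methoxy-6-(trimethylsilyl)phenyl trifluoromethanesulfonate | COc1c(Br)cc([Si](C)(C)C)c(OS(=O)(=O)C(F)(F)F)c1Br
A5 | alternative 2 | 2,4-dibromo-3,6-dimethoxyphenol | COc1cc(Br)c(OC)c(Br)c1O
A6 | alternative 3 | 4-(2,4-dibromo-3,6-dimethoxyphenoxy)-2,5-bis(trimethylsilyl)phenol | COc1cc(Br)c(OC)c(Br)c1Oc1cc([Si](C)(C)C)c(O)cc1[Si](C)(C)C
A7 | alternative 3 | pentacarbonyl[(2,4-dibromo-3,6-dimethoxyphenoxy)(1-trimethylsilylvinyl)carbene]chromium | C=C([Si](C)(C)C)C(Oc1c(OC)cc(Br)c(OC)c1Br)=[Cr](=C=O)(=C=O)(=C=O)(=C=O)=C=O
A8 | alternative 3 | trimethylsilylacetylene | C#C[Si](C)(C)C
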